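**Assumption:** The BINOL (Step 8) and TsDPEN (Step 13) enantiomers are assigned by analogy to give (10S) and (14S) in cembrane numbering (C1–C20). They should be confirmed by Mosher analysis. The target is (1S,2S,10S,14S). Farnesyl-type chain geometries are all E, as in the target.

## Retrosynthetic overview
1. The 14-membered ring is closed last, by forming C1–C2. A BF3-promoted macrocyclic SE′ allylation of the C2 aldehyde by a 3-(stannylmethyl)butenolide gives the trans-fused α-methylene-γ-lactone, the syn C2 carbinol and the exocyclic methylene in one step (the new step).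
2. The butenolide (first ring formed) comes from RCM of an acrylate ester of an unsymmetrical divinyl carbinol. C14 (S) comes from Noyori transfer hydrogenation of an ynone.
3. The ynone comes from NHK coupling of an E-trisubstituted vinyl iodide with TMS-propynal. The vinyl iodide comes from Negishi carboalumination of a homopropargylic acetate, and C10 (S) comes from Keck propargylation of an enal.
4. The C2–C10 E,E-enal is built from two 3-butyn-1-ol units by carboalumination/iodination, Negishi coupling and formylation.
5. Ring order: the lactone (RCM) first, then the carbocycle last.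

## Route

**Step 1**
Reactants: 1 but-3-yn-1-ol
Product: 2 PMB ether of but-3-yn-1-ol
Conditions: NaH, PMBCl, TBAI (cat.), THF, 0 °C → rt
Reagents that add atoms: PMBCl, COc1ccc(CCl)cc1
Why: Williamson etherification of the alcohol; the alkyne C–H is not deprotonated by NaH.

**Step 2**
Reactants: 2
Product: 3 (E)-vinyl iodide, PMB ether of (E)-4-iodo-3-methylbut-3-en-1-ol
Conditions: AlMe3, Cp2ZrCl2, (CH2Cl)2, rt; then I2, THF, –30 °C
Reagents that add atoms: trimethylaluminum, C[Al](C)C; iodine, II
Why: Negishi Zr-catalysed syn-methylalumination puts Me on the internal carbon, so iodinolysis gives the E-trisubstituted vinyl iodide.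

**Step 3**
Reactants: 4 4-(trimethylsilyl)but-3-yn-1-ol
Product: 5 (4-iodobut-1-yn-1-yl)trimethylsilane
Conditions: PPh3, I2, imidazole, Et2O/MeCN, 0 °C
Reagents that add atoms: iodine, II
Why: Appel/Garegg–Samuelsson iodination of a primary alcohol by SN2; the TMS-alkyne is untouched.

**Step 4**
Reactants: 3 and 5
Product: 6 TMS-enyne (C2–C9 skeleton)
Conditions: (i) Zn dust, LiCl, BrCH2CH2Br/TMSCl (cat.), THF, 40 °C; (ii) 3, Pd(PPh3)4 (5 mol %), THF, 50 °C
Reagents that add atoms: none
Why: Knochel zinc insertion followed by Pd-catalysed Negishi sp3–sp2 coupling forms the C5–C6 bond with retention of the E-alkene.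

**Step 5**
Reactants: 6
Product: 7 terminal alkyne
Conditions: K2CO3, MeOH, rt
Reagents that add atoms: none
Why: Base-mediated protodesilylation of the alkynyl–TMS bond, which sets up the next carboalumination.

**Step 6**
Reactants: 7
Product: 8 (E,E)-dienyl vinyl iodide (C9–I, Me on C8)
Conditions: AlMe3, Cp2ZrCl2, (CH2Cl)2, rt; then I2, THF, –30 °C
Reagents that add atoms: trimethylaluminum, C[Al](C)C; iodine, II
Why: Negishi carboalumination is selective for the terminal alkyne over the trisubstituted alkene and gives the E-vinyl iodide.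

**Step 7**
Reactants: 8
Product: 9 (2E,6E)-9-(PMBO)-3,7-dimethylnona-2,6-dienal (C10 aldehyde)
Conditions: t-BuLi (2.1 equiv), Et2O, –78 °C; then DMF
Reagents that add atoms: DMF, CN(C)C=O
Why: Li–I exchange proceeds with retention of alkene geometry, and DMF formylation (Bouveault) gives the E-enal.

**Step 8**
Reactants: 9 and 10 allenyltributylstannane
Product: 11 (4S,5E,9E)-12-(PMBO)-6,10-dimethyldodeca-5,9-dien-1-yn-4-ol (C10 carbinol)
Conditions: (S)-BINOL (20 mol %), Ti(OiPr)4 (10 mol %), 4 Å MS, CH2Cl2, –20 °C
Reagents that add atoms: none besides reactant 10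
Why: Keck Ti–BINOL asymmetric propargylation; the allenylstannane adds SE2′ through an open transition state, and the chiral Lewis acid sets C10 (S).

**Step 9**
Reactants: 11
Product: 12 acetate of 11 (C10–OAc)
Conditions: Ac2O, Et3N, DMAP, CH2Cl2, 0 °C
Reagents that add atoms: acetic anhydride, CC(=O)OC(C)=O
Why: Acylation with retention at C10; this installs the target's C10 acetate early.

**Step 10**
Reactants: 12
Product: 13 (1E)-vinyl iodide (C13–I, Me on C12) with C10–OAc
Conditions: AlMe3, Cp2ZrCl2, (CH2Cl)2, rt; then I2, THF, –30 °C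
Reagents that add atoms: trimethylaluminum, C[Al](C)C; iodine, II
Why: Negishi carboalumination of the terminal alkyne gives the E-trisubstituted C12=C13 alkene; the hindered secondary acetate and the PMB ether survive.

**Step 11**
Reactants: 13 and 14 3-(trimethylsilyl)propynal
Product: 15 TMS-propargylic alcohol, mixture of C14 epimers, C10 (S) retained
Conditions: CrCl2 (6 equiv), NiCl2 (0.1 mol %), DMF, rt
Reagents that add atoms: none besides reactant 14
Why: Nozaki–Hiyama–Kishi alkenylation forms C13–C14 with retention of E-geometry; the C14 stereochemistry is deliberately not controlled here.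

**Step 12**
Reactants: 15
Product: 16 ynone
Conditions: Dess–Martin periodinane, NaHCO3, CH2Cl2, 0 °C
Reagents that add atoms: none
Why: Oxidation removes the uncontrolled C14 centre.

**Step 13**
Reactants: 16
Product: 17 (14S)-TMS-propargylic alcohol
Conditions: RuCl[(S,S)-TsDPEN](p-cymene) (2 mol %), i-PrOH, 25 °C
Reagents that add atoms: none
Why: Noyori–Ikariya asymmetric transfer hydrogenation sets C14 (S) by catalyst control (the linear alkyne is the aryl-like directing group), overriding the remote C10 centre.

**Step 14**
Reactants: 17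
Product: 18 terminal propargylic alcohol
Conditions: TBAF, AcOH (1:1), THF, 0 °C
Reagents that add atoms: none
Why: Buffered fluoride protodesilylation leaves the acetate and the secondary carbinol intact.

**Step 15**
Reactants: 18
Product: 19 divinyl carbinol (C14 as drawn)
Conditions: H2 (1 atm), Lindlar catalyst, quinoline, EtOAc/hexanes, rt
Reagents that add atoms: none (H2 adds only hydrogen)
Why: Lindlar syn-semihydrogenation converts the terminal alkyne to a vinyl group and leaves the trisubstituted alkenes untouched. The C14 geometry is unchanged; its CIP label becomes R because the priorities change.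

**Step 16**
Reactants: 20 methyl 2-(hydroxymethyl)acrylate
Product: 21 methyl 2-[(tert-butyldimethylsilyloxy)methyl]acrylate
Conditions: TBSCl, imidazole, DMF, 0 °C
Reagents that add atoms: TBSCl, CC(C)(C)[Si](C)(C)Cl
Why: Silylation of the primary allylic alcohol.

**Step 17**
Reactants: 21
Product: 22 2-[(TBSO)methyl]acrylic acid
Conditions: LiOH, THF/H2O, 0 °C
Reagents that add atoms: none
Why: Saponification of the methyl ester; the TBS ether survives at 0 °C.

**Step 18**
Reactants: 19 and 22
Product: 23 acrylate ester of the divinyl carbinol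
Conditions: 2,4,6-Cl3C6H2COCl, Et3N, THF; then 19, DMAP, toluene, rt
Reagents that add atoms: none (the trichlorobenzoyl chloride is only an activator)
Why: Yamaguchi esterification acylates the secondary alcohol with retention at C14.

**Step 19**
Reactants: 23
Product: 24 (14S)-3-(TBSOCH2)-5-alkenylbutenolide (first ring, C14 (S))
Conditions: Hoveyda–Grubbs II (10 mol %), Ti(OiPr)4 (0.3 equiv), CH2Cl2 (5 mM), 40 °C
Reagents that add atoms: none (ethylene is lost)
Why: Ring-closing metathesis joins the acrylate and the monosubstituted vinyl group to form the five-membered butenolide; the trisubstituted alkenes are too hindered to react and C14 is untouched.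

**Step 20**
Reactants: 24
Product: 25 C17 allylic alcohol
Conditions: CSA (0.1 equiv), MeOH/CH2Cl2 (1:1), 0 °C
Reagents that add atoms: none
Why: Acid-catalysed methanolysis removes the primary TBS ether selectively; the PMB ether, acetate and butenolide survive (no base, so C14–H is not racemised).

**Step 21**
Reactants: 25
Product: 26 3-(bromomethyl)butenolide
Conditions: CBr4, PPh3, CH2Cl2, 0 °C
Reagents that add atoms: carbon tetrabromide, BrC(Br)(Br)Br
Why: Appel SN2 bromination of the activated allylic alcohol.

**Step 22**
Reactants: 26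
Product: 27 primary alcohol (C2–OH)
Conditions: DDQ, CH2Cl2/pH 7 phosphate buffer (10:1), 0 °C
Reagents that add atoms: none
Why: DDQ oxidative PMB cleavage is selective for the electron-rich benzyl ether, and the buffer protects the allylic bromide.

**Step 23**
Reactants: 27
Product: 28 β,γ-unsaturated aldehyde (C2 CHO) bromide
Conditions: Dess–Martin periodinane, NaHCO3, CH2Cl2, 0 °C (crude used at once)
Reagents that add atoms: none
Why: Buffered oxidation of the primary alcohol avoids deconjugation of the β,γ-enal.

**Step 24**
Reactants: 28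
Product: 29 allylstannane aldehyde (C17–SnMe3)
Conditions: Me3SnSnMe3 (1.1 equiv), Pd(PPh3)4 (3 mol %), THF, 25 °C, 1 h (crude used at once)
Reagents that add atoms: hexamethylditin, C[Sn](C)(C)[Sn](C)(C)C
Why: Pd(0) oxidative addition into the very reactive 2-(bromomethyl)enoate followed by Sn–Sn transmetalation gives the allylstannane (Stille-type stannylation).

**Step 25**
Reactants: 29
Product: 30 kericembrenolide D (1S,2S,10S,14S)
Conditions: BF3·OEt2 (3 equiv), CH2Cl2, 2 mM, slow addition of 29 at –78 °C → –40 °C; NaHCO3 quench
Reagents that add atoms: none (Me3Sn is lost as Me3SnF; workup adds only H)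
Why: Lewis-acid-promoted intramolecular SE′ allylation closes the 14-membered ring, with the lactone face set anti to C13 and C2 set by an open synclinal transition state. Proposed new method: BF3 activates the C2 aldehyde and the ring-fixed E-allylstannane (C17–Sn, C15=C1) attacks through C1 via an open synclinal transition state, not a chair, so the E-allyl geometry gives the syn C1/C2 relationship, whereas chair allylmetals (Cr, Zn, In, B) would give the anti epimer. The aldehyde approaches the butenolide face anti to the C14–C13 bond, giving the trans-fused lactone. Loss of Me3Sn+ from the β-stannyl cation forms the exocyclic C15=C17 methylene, and 2 mM dilution favours 14-membered closure over oligomerisation. The closest known chemistry is Yamamoto/Keck/Marshall allylstannane–aldehyde additions (including intramolecular macrocyclisations) and additions of 2-(stannylmethyl)acrylates to aldehydes. A 3-(stannylmethyl)butenolide closing a cembranolide ring to form the trans-α-methylene lactone and syn carbinol in one step has not been shown.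

## Compound list
1 | but-3-yn-1-ol | C#CCCO | starting material
2 | PMB ether of but-3-yn-1-ol | C#CCCOCc1ccc(OC)cc1 | intermediate
3 | PMB ether of (E)-4-iodo-3-methylbut-3-en-1-ol | I/C=C(\C)CCOCc1ccc(OC)cc1 | intermediate
4 | 4-(trimethylsilyl)but-3-yn-1-ol | C[Si](C)(C)C#CCCO | starting material
5 | (4-iodobut-1-yn-1-yl)trimethylsilane | C[Si](C)(C)C#CCCI | intermediate
6 | PMB ether of (E)-8-TMS-3-methyloct-3-en-7-yn-1-ol | C[Si](C)(C)C#CCC/C=C(\C)CCOCc1ccc(OC)cc1 | intermediate
7 | PMB ether of (E)-3-methyloct-3-en-7-yn-1-ol | C#CCC/C=C(\C)CCOCc1ccc(OC)cc1 | intermediate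
8 | PMB ether of (3E,7E)-8-iodo-3,7-dimethylocta-3,7-dien-1-ol | I/C=C(\C)CC/C=C(\C)CCOCc1ccc(OC)cc1 | intermediate
9 | (2E,6E)-9-(PMBO)-3,7-dimethylnona-2,6-dienal | O=C/C=C(\C)CC/C=C(\C)CCOCc1ccc(OC)cc1 | intermediate
10 | allenyltributylstannane | C=C=C[Sn](CCCC)(CCCC)CCCC | starting material
11 | (4S,5E,9E)-12-(PMBO)-6,10-dimethyldodeca-5,9-dien-1-yn-4-ol | C#CC[C@H](O)/C=C(\C)CC/C=C(\C)CCOCc1ccc(OC)cc1 | intermediate
12 | acetate of 11 | C#CC[C@H](OC(C)=O)/C=C(\C)CC/C=C(\C)CCOCc1ccc(OC)cc1 | intermediate
13 | (1E,4S,5E,9E)-1-iodo-12-(PMBO)-2,6,10-trimethyldodeca-1,5,9-trien-4-yl acetate | I/C=C(\C)C[C@H](OC(C)=O)/C=C(\C)CC/C=C(\C)CCOCc1ccc(OC)cc1 | intermediate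
14 | 3-(trimethylsilyl)propynal | C[Si](C)(C)C#CC=O | starting material
15 | TMS-propargylic alcohol, C14 epimeric mixture (10S) | C[Si](C)(C)C#CC(O)/C=C(\C)C[C@H](OC(C)=O)/C=C(\C)CC/C=C(\C)CCOCc1ccc(OC)cc1 | intermediate
16 | TMS-ynone (10S) | C[Si](C)(C)C#CC(=O)/C=C(\C)C[C@H](OC(C)=O)/C=C(\C)CC/C=C(\C)CCOCc1ccc(OC)cc1 | intermediate
17 | (14S)-TMS-propargylic alcohol | C[Si](C)(C)C#C[C@@H](O)/C=C(\C)C[C@H](OC(C)=O)/C=C(\C)CC/C=C(\C)CCOCc1ccc(OC)cc1 | intermediate
18 | (14S)-terminal propargylic alcohol | C#C[C@@H](O)/C=C(\C)C[C@H](OC(C)=O)/C=C(\C)CC/C=C(\C)CCOCc1ccc(OC)cc1 | intermediate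
19 | divinyl carbinol (C14 as drawn, R by CIP) | C=C[C@@H](O)/C=C(\C)C[C@H](OC(C)=O)/C=C(\C)CC/C=C(\C)CCOCc1ccc(OC)cc1 | intermediate
20 | methyl 2-(hydroxymethyl)acrylate | C=C(CO)C(=O)OC | starting material
21 | methyl 2-[(TBSO)methyl]acrylate | C=C(CO[Si](C)(C)C(C)(C)C)C(=O)OC | intermediate
22 | 2-[(TBSO)methyl]acrylic acid | C=C(CO[Si](C)(C)C(C)(C)C)C(=O)O | intermediate
23 | acrylate ester of 19 | C=C(CO[Si](C)(C)C(C)(C)C)C(=O)O[C@H](C=C)/C=C(\C)C[C@H](OC(C)=O)/C=C(\C)CC/C=C(\C)CCOCc1ccc(OC)cc1 | intermediate
24 | (14S)-butenolide, 3-CH2OTBS, 2-PMB ether, 10-OAc | O=C1O[C@@H](/C=C(\C)C[C@H](OC(C)=O)/C=C(\C)CC/C=C(\C)CCOCc2ccc(OC)cc2)C=C1CO[Si](C)(C)C(C)(C)C | intermediate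
25 | C17 allylic alcohol | O=C1O[C@@H](/C=C(\C)C[C@H](OC(C)=O)/C=C(\C)CC/C=C(\C)CCOCc2ccc(OC)cc2)C=C1CO | intermediate
26 | C17 allylic bromide | O=C1O[C@@H](/C=C(\C)C[C@H](OC(C)=O)/C=C(\C)CC/C=C(\C)CCOCc2ccc(OC)cc2)C=C1CBr | intermediate
27 | bromide with free C2–OH | O=C1O[C@@H](/C=C(\C)C[C@H](OC(C)=O)/C=C(\C)CC/C=C(\C)CCO)C=C1CBr | intermediate
28 | bromide with C2 aldehyde | O=C1O[C@@H](/C=C(\C)C[C@H](OC(C)=O)/C=C(\C)CC/C=C(\C)CC=O)C=C1CBr | intermediate
29 | allylstannane aldehyde | O=C1O[C@@H](/C=C(\C)C[C@H](OC(C)=O)/C=C(\C)CC/C=C(\C)CC=O)C=C1C[Sn](C)(C)C | intermediate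
30 | kericembrenolide D | C=C1C(=O)O[C@H]2/C=C(\C)C[C@H](OC(C)=O)/C=C(\C)CC/C=C(\C)C[C@H](O)[C@H]12 | target

## Totals and risks
Total steps: 25. Longest linear sequence: 22 steps (Steps 1, 2, 4–15, 18–25). Two short branches feed it: the iodide branch (Step 3) and the acrylic acid branch (Steps 16–17).

Three steps most likely to fail:
1. **Step 25, the new macrocyclic SE′ allylation.** The butenolidyl stannane is electron-poor, and BF3 could trigger Prins-type or deconjugation side reactions. The syn selectivity is also unproven. Fallback (known chemistry, different mechanism): skip Step 24 and treat bromide 28 with CrCl2/cat. NiCl2 in DMF. This intramolecular NHK closes the ring through a chair Cr-allyl transition state. It should give the trans lactone but the anti (2R) epimer. Invert C2 by Mitsunobu (p-nitrobenzoic acid, DIAD, PPh3) followed by mild methanolysis to reach 30.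
2. **Step 19, the RCM.** An α-substituted acrylate on a hindered bis-allylic secondary ester in the presence of three trisubstituted alkenes may give low conversion. Fallback: RCM the plain acrylate ester of 19, which is easier, to give the 3-unsubstituted 5-alkenylbutenolide. Then install C17 by α-iodination (I2, pyridine) and Pd-Stille coupling with Bu3SnCH2OH. This rejoins the route at allylic alcohol 25.
3. **Step 13, the Ru transfer hydrogenation of enynone 16.** Enantio- and diastereoselectivity for an alkenyl/alkynyl ketone is uncertain. Fallback: lipase-mediated kinetic resolution (Amano PS, vinyl acetate) of epimeric carbinol 15, or an alternative reduction such as Midland Alpine-borane or (S)-CBS. The resolution changes the strategy from asymmetric reduction to separation of C14 epimers.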